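Follow one molecule of partner.

in all of them: substrate 1.1 M
- maple: partner 0.66 M; protic impurity 0.028 M; run made earlier
- larch: partner 0.66 M; protic impurity 0.11 M; run made earlier
- oak: partner 1.3 M; protic impurity 0.055 M; run made earlier
- flask: partner 0.660 M; protic impurity 0.0550 M; time 8.0 d

| run | time / d | substrate / % | target / % |
|---|---|---|---|
| maple | 1.25 | 43.0 | 38.3 |
| maple | 2.50 | 42.5 | 37.9 |
| maple | 4.00 | 42.4 | 38.1 |
| maple | 5.00 | 42.7 | 38.5 |
| larch | 0.625 | 50.0 | 32.1 |
| larch | 1.67 | 50.0 | 33.2 |
| larch | 3.00 | 50.0 | 33.6 |
| larch | 5.00 | 50.0 | 32.5 |
| oak | 0.625 | 4.3 | 60.7 |
| oak | 1.67 | 0 | 66.5 |
| oak | 3.00 | 0 | 66.3 |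
| oak | 5.00 | 0 | 66.9 |

(scatter of a reading: 0.5 percentage points)

- the earlier runs were read with a standard deviation of 0.5 percentage points
- the reaction counts as stopped when no species that holds the substrate changes by six tenths of a point or more over the second half of the time

* why nothing more happens at 8.0 d, or that something still does (the partner has run out first / it is still moving / all of the substrate has reacted / forward and back rates have come level)
* part of the substrate gone at 8.0 d
* the target standing at 8.0 d, as a percentage of the substrate charged

One fork on its way leads to the protic impurity, and the readings suggest that this fork takes partner one for one against the impurity's charge. In the larch run, partner minus impurity comes to 50.0 % of the substrate charge, and 50.0 % of the substrate is gone. In the maple run the same subtraction gives 57.5 % against a mean of 57.4 % gone. In the oak run it gives 113 %, more than the charge, and the substrate reads 0 %. The earlier runs read flat by 1.67 d, well before 8.0 d, so this flask should stand still at the asked time, with the partner as limiting reagent and a spendable partner of 55.0 % of the substrate charge as its conversion.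

A further fork belongs to the reacted substrate. The oak run, whose substrate reads 0 % from 1.67 d on, gives the fork share, target standing per substrate gone, as 66.6 %, so the flask should hold 36.6 % of target. The weak link is that this share was read with partner in excess, whereas this flask should stop with substrate over. The larch run, short of partner, reforges it: its last readings give 66.2 %, a reading 0.40 percentage points lower, which would put the flask's target at 36.4 %.

The forecast says that the partner has run out first, with 55 % (54.2 % to 55.8 %) gone and 36.6 % (35.8 % to 37.4 %) of target, on the ground that “the plateau follows the partner left after the impurity takes its share 1:1”.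

The flask at 8.0 d shows that the partner has run out first, with 0 % of its partner left, 55.0 % of the substrate gone and 36.7 % as target.

    substrate + partner → intermediate (k = 0.0100 L mol⁻¹ min⁻¹)
    intermediate → target (k = 0.00320 min⁻¹)
    partner + protic impurity → quenched reagent (k = 0.100 L mol⁻¹ min⁻¹)
    intermediate → decomposed reagent (k = 0.00160 min⁻¹)

The flask's substrate gone, taken at the fork share 66.6 %, makes 36.6 % of target against the 36.7 % it shows. For a neighbour flask charged with 0.40 M of partner, its other charges and the time as in this flask, the same subtraction reckons a spendable partner of 31.4 % of its substrate charge, and the same share turns that into a reckoned 20.9 % of target. That neighbour ends with 0 % of its partner left, 31.5 % of its substrate gone and 21.0 % as target.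

The runs come from a simulation on assumed constants, noise included.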